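**Retrosynthetic overview**
1. The tetronic acid ring is the only ring built and is closed last, by Dieckmann condensation of the (Z)-2-(propanoyloxy) enoate 31 (from iodide 26 via alkyllithium 28, diethyl oxalate and propanoic anhydride). This avoids the tetronate aldol and any epimerisable α-methyl aldehyde.
2. The E,E-diene is cut at its central C7–C8 single bond: one-pot Zr-catalysed methylalumination of alkynol 23, then Pd/Zn cross-coupling with (E)-iodoalkene 14. No carbonyl olefination is used.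
3. Both methyl stereocentres come from sparteine-controlled lithiation–borylation of ethyl carbamate 3 with primary boronic esters 7 and 17: (+)-sparteine gives 10S, (−)-sparteine gives 2R. The C–B bond is then converted with retention into C–C≡CH (10 → 12) or C–CH2OH (20 → 23).
4. Ring order: the furan is bought as 3-bromofuran and carried through; the pinacol boronate rings are temporary; the butenolide ring is formed in step 14.

Assumption: the target is taken as drawn, (5Z)-5-[(2R,6E,8E,10S)-13-(furan-3-yl)-2,6,10-trimethyltrideca-6,8-dien-1-ylidene]-4-hydroxy-3-methylfuran-2(5H)-one, and both sparteine enantiomers are taken as catalogue chemicals.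

**Route**

Step 1
Reactants: 1 N,N-diisopropylcarbamoyl chloride; 2 ethanol
Product: 3 ethyl N,N-diisopropylcarbamate
Conditions: Et3N (1.2 equiv), CH2Cl2, reflux, 16 h
Reagents that add atoms: none
Why: Acyl substitution (O-carbamoylation) of ethanol gives the Hoppe-type carbamate needed for both asymmetric lithiations; no stereocentre is involved.

Step 2
Reactants: 4 3-bromofuran; 5 2-allyl-4,4,5,5-tetramethyl-1,3,2-dioxaborolane
Product: 6 3-(prop-2-en-1-yl)furan
Conditions: Pd(PPh3)4 (5 mol %), CsF (3 equiv), THF, 65 °C; product kept as a concentrated Et2O/pentane solution (volatile)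
Reagents that add atoms: none
Why: Suzuki–Miyaura allylation of the heteroaryl bromide with the fluoride-activated allylboronate installs the three-carbon tether on the furan.

Step 3
Reactants: 6 3-(prop-2-en-1-yl)furan
Product: 7 2-[3-(furan-3-yl)propyl]-4,4,5,5-tetramethyl-1,3,2-dioxaborolane
Conditions: [Ir(cod)Cl]2 (1.5 mol %), dppm (3 mol %), pinacolborane (1.2 equiv), CH2Cl2, rt
Reagents that add atoms: pinacolborane, [H]B1OC(C)(C)C(C)(C)O1
Why: Ir-catalysed anti-Markovnikov hydroboration of the terminal alkene gives the linear primary boronic ester, and the aromatic furan is inert.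

Step 4
Reactants: 3 ethyl N,N-diisopropylcarbamate; 7 2-[3-(furan-3-yl)propyl]-4,4,5,5-tetramethyl-1,3,2-dioxaborolane
Product: 10 2-[(2S)-5-(furan-3-yl)pentan-2-yl]-4,4,5,5-tetramethyl-1,3,2-dioxaborolane, via lithiated carbamate 8 (not isolated), via lithium boronate complex 9 (not isolated)
Conditions: 3 (1.3 equiv), (+)-sparteine (1.3 equiv), s-BuLi (1.25 equiv), Et2O, −78 °C, 5 h; 7 (1.0 equiv), −78 °C, 1 h; MgBr2·OEt2 (1.3 equiv), then 35 °C, 16 h
Reagents that add atoms: none
Why: Lithiation–borylation: Hoppe sparteine-directed deprotonation gives (R)-8, which is borylated with retention and undergoes invertive 1,2-metallate rearrangement, setting the future C-10 stereocentre as S.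

Step 5
Reactants: 10 2-[(2S)-5-(furan-3-yl)pentan-2-yl]-4,4,5,5-tetramethyl-1,3,2-dioxaborolane
Product: 12 3-[(4S)-4-methylhex-5-yn-1-yl]furan, via 2-bromoalkene 11 (not isolated)
Conditions: CH2=CHBr (3 equiv), LiN(iPr)2 (2.5 equiv) added to 10 in THF/Et2O at −95 °C (in-situ trapping), → −78 °C; I2 (1.2 equiv), MeOH, −78 °C; NaOMe, MeOH, → rt; solvent switch; Bu4NF·3H2O (5 equiv), DMF, 60 °C
Reagents that add atoms: vinyl bromide, C=CBr
Why: Enantiospecific deborylative alkynylation: Zweifel-type 1,2-migration of the stereogenic carbon from boron to the α-bromovinyl carbon with retention, anti-deiodoboration, then fluoride-mediated dehydrobromination, so C-10 stays S.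

Step 6
Reactants: 12 3-[(4S)-4-methylhex-5-yn-1-yl]furan
Product: 14 3-[(4S,5E)-6-iodo-4-methylhex-5-en-1-yl]furan, via alkenyl-Zr(Cl)Cp2 species 13 (not isolated)
Conditions: Cp2Zr(H)Cl (1.3 equiv), THF, rt, 1 h, dark; I2 (1.1 equiv), THF, 0 °C; Na2S2O3 (aq)
Reagents that add atoms: iodine, [I][I]
Why: Schwartz hydrozirconation is syn and puts Zr on the terminal carbon, and iodinolysis with retention gives the E-iodoalkene that fixes the 8E geometry.

Step 7
Reactants: 15 (5-chloropent-1-yn-1-yl)trimethylsilane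
Product: 17 trimethyl[5-(4,4,5,5-tetramethyl-1,3,2-dioxaborolan-2-yl)pent-1-yn-1-yl]silane, via alkylmagnesium chloride 16 (not isolated)
Conditions: Mg turnings (1.5 equiv), BrCH2CH2Br (cat.), THF, reflux; 2-isopropoxy-4,4,5,5-tetramethyl-1,3,2-dioxaborolane (1.2 equiv), −78 °C → rt; NH4Cl (aq)
Reagents that add atoms: 2-isopropoxy-4,4,5,5-tetramethyl-1,3,2-dioxaborolane, CC(C)OB1OC(C)(C)C(C)(C)O1
Why: Grignard formation and electrophilic borylation with the isopropoxy boronate give the primary pinacol boronic ester, with the alkyne masked as its silane.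

Step 8
Reactants: 3 ethyl N,N-diisopropylcarbamate; 17 trimethyl[5-(4,4,5,5-tetramethyl-1,3,2-dioxaborolan-2-yl)pent-1-yn-1-yl]silane
Product: 20 trimethyl[(6R)-6-(4,4,5,5-tetramethyl-1,3,2-dioxaborolan-2-yl)hept-1-yn-1-yl]silane, via lithiated carbamate 18 (not isolated), via lithium boronate complex 19 (not isolated)
Conditions: 3 (1.3 equiv), (−)-sparteine (1.3 equiv), s-BuLi (1.25 equiv), Et2O, −78 °C, 5 h; 17 (1.0 equiv), −78 °C, 1 h; MgBr2·OEt2 (1.3 equiv), then 35 °C, 16 h
Reagents that add atoms: none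
Why: The same lithiation–borylation with the other sparteine enantiomer gives (S)-18, then borylation with retention and invertive 1,2-migration, setting the future C-2 stereocentre (R in 20).

Step 9
Reactants: 20 trimethyl[(6R)-6-(4,4,5,5-tetramethyl-1,3,2-dioxaborolan-2-yl)hept-1-yn-1-yl]silane
Product: 23 (2R)-2-methylhept-6-yn-1-ol, via homologated boronic ester 21 (not isolated), via silylated alkynol 22 (not isolated)
Conditions: BrCH2Cl (2.5 equiv), n-BuLi (2.0 equiv), THF, −78 °C → rt; 2 M NaOH, 30% H2O2, 0 °C → rt; MeOH, rt, 3 h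
Reagents that add atoms: bromochloromethane, ClCBr; hydrogen peroxide, OO
Why: Matteson homologation (chloromethyllithium insertion) and alkaline peroxide oxidation of C–B both proceed with retention, and the same basic methanol cleaves the C(sp)–Si bond, so the stereocentre is carried unchanged into 23.

Step 10
Reactants: 23 (2R)-2-methylhept-6-yn-1-ol; 14 3-[(4S,5E)-6-iodo-4-methylhex-5-en-1-yl]furan
Product: 25 (2R,6E,8E,10S)-13-(furan-3-yl)-2,6,10-trimethyltrideca-6,8-dien-1-ol, via alkenyl-AlMe2 species 24 (not isolated)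
Conditions: AlMe3 (3 equiv), Cp2ZrCl2 (0.25 equiv), CH2Cl2, 0 °C → rt, 16 h; volatiles removed in vacuo; 14 (0.85 equiv), ZnCl2 (0.5 equiv), Pd(PPh3)4 (5 mol %), THF, rt, 6 h; aq. potassium sodium tartrate
Reagents that add atoms: trimethylaluminium, C[Al](C)C
Why: Negishi Zr-catalysed syn-methylalumination (methyl to the internal carbon, Al terminal) fixes the 6E trisubstituted alkene, and in-situ Negishi cross-coupling with 14 proceeds with retention at both alkenes to give the E,E-diene.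

Step 11
Reactants: 25 (2R,6E,8E,10S)-13-(furan-3-yl)-2,6,10-trimethyltrideca-6,8-dien-1-ol
Product: 26 3-[(4S,5E,7E,12R)-13-iodo-4,8,12-trimethyltrideca-5,7-dien-1-yl]furan
Conditions: PPh3 (1.3 equiv), imidazole (1.5 equiv), I2 (1.3 equiv), CH2Cl2, 0 °C → rt, dark
Reagents that add atoms: iodine, [I][I]
Why: Appel-type iodination replaces the primary hydroxyl by SN2 at CH2, leaving the adjacent stereocentre and the diene untouched.

Step 12
Reactants: 26 3-[(4S,5E,7E,12R)-13-iodo-4,8,12-trimethyltrideca-5,7-dien-1-yl]furan; 27 diethyl oxalate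
Product: 29 ethyl (4R,8E,10E,12S)-15-(furan-3-yl)-4,8,12-trimethyl-2-oxopentadeca-8,10-dienoate, via alkyllithium 28 (not isolated)
Conditions: t-BuLi (2.05 equiv), Et2O/pentane, −78 °C, 20 min; cannulated into 27 (3 equiv), Et2O, −78 °C, 1 h; NH4Cl (aq), −78 °C → rt
Reagents that add atoms: none
Why: Iodine–lithium exchange followed by mono-acylation of the alkyllithium with excess oxalate (tetrahedral adduct stable at −78 °C) gives the α-keto ester, whose stereocentre is β to the ketone and cannot epimerise.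

Step 13
Reactants: 29 ethyl (4R,8E,10E,12S)-15-(furan-3-yl)-4,8,12-trimethyl-2-oxopentadeca-8,10-dienoate; 30 propanoic anhydride
Product: 31 ethyl (2Z,4R,8E,10E,12S)-15-(furan-3-yl)-4,8,12-trimethyl-2-(propanoyloxy)pentadeca-2,8,10-trienoate
Conditions: 30 (1.5 equiv), Et3N (2 equiv), DMAP (10 mol %), CH2Cl2, 0 °C → rt
Reagents that add atoms: none
Why: DMAP-catalysed O-acylation of the α-keto ester enol gives the favoured Z-enol ester (alkyl group trans to the ester), which fixes the later 5Z ylidene geometry.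

Step 14
Reactants: 31 ethyl (2Z,4R,8E,10E,12S)-15-(furan-3-yl)-4,8,12-trimethyl-2-(propanoyloxy)pentadeca-2,8,10-trienoate
Product: 32 (5Z)-5-[(2R,6E,8E,10S)-13-(furan-3-yl)-2,6,10-trimethyltrideca-6,8-dien-1-ylidene]-4-hydroxy-3-methylfuran-2(5H)-one
Conditions: LiN(SiMe3)2 (2.5 equiv), THF, −78 → 0 °C; 1 M HCl to pH 3, 0 °C
Reagents that add atoms: none
Why: Dieckmann (Lacey-type) condensation: the propanoate enolate attacks the neighbouring ester 5-exo-trig and loss of ethoxide gives the stabilised tetronate anion, closing the butenolide ring with the Z-enol-ester geometry retained in the ylidene.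

**Compound list**

1 | N,N-diisopropylcarbamoyl chloride | CC(C)N(C(C)C)C(=O)Cl | starting material
2 | ethanol | CCO | starting material
3 | ethyl N,N-diisopropylcarbamate | CCOC(=O)N(C(C)C)C(C)C | intermediate
4 | 3-bromofuran | Brc1ccoc1 | starting material
5 | 2-allyl-4,4,5,5-tetramethyl-1,3,2-dioxaborolane | C=CCB1OC(C)(C)C(C)(C)O1 | starting material
6 | 3-(prop-2-en-1-yl)furan | C=CCc1ccoc1 | intermediate
7 | 2-[3-(furan-3-yl)propyl]-4,4,5,5-tetramethyl-1,3,2-dioxaborolane | CC1(C)OB(CCCc2ccoc2)OC1(C)C | intermediate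
8 | (R)-1-lithioethyl N,N-diisopropylcarbamate, (+)-sparteine complex | [Li][C@H](C)OC(=O)N(C(C)C)C(C)C | intermediate
9 | lithium [(1R)-1-(diisopropylcarbamoyloxy)ethyl][3-(furan-3-yl)propyl](pinacolato)borate | [Li+].CC1(C)O[B-](CCCc2ccoc2)([C@H](C)OC(=O)N(C(C)C)C(C)C)OC1(C)C | intermediate
10 | 2-[(2S)-5-(furan-3-yl)pentan-2-yl]-4,4,5,5-tetramethyl-1,3,2-dioxaborolane | CC1(C)OB(OC1(C)C)[C@@H](C)CCCc1ccoc1 | intermediate
11 | 3-[(4S)-5-bromo-4-methylhex-5-en-1-yl]furan | C=C(Br)[C@@H](C)CCCc1ccoc1 | intermediate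
12 | 3-[(4S)-4-methylhex-5-yn-1-yl]furan | C#C[C@@H](C)CCCc1ccoc1 | intermediate
13 | chlorobis(cyclopentadienyl)[(1E,3S)-6-(furan-3-yl)-3-methylhex-1-en-1-yl]zirconium | Cl[Zr](/C=C/[C@@H](C)CCCc1ccoc1)(C1C=CC=C1)C1C=CC=C1 | intermediate
14 | 3-[(4S,5E)-6-iodo-4-methylhex-5-en-1-yl]furan | I/C=C/[C@@H](C)CCCc1ccoc1 | intermediate
15 | (5-chloropent-1-yn-1-yl)trimethylsilane | C[Si](C)(C)C#CCCCCl | starting material
16 | chloro[5-(trimethylsilyl)pent-4-yn-1-yl]magnesium | C[Si](C)(C)C#CCCC[Mg]Cl | intermediate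
17 | trimethyl[5-(4,4,5,5-tetramethyl-1,3,2-dioxaborolan-2-yl)pent-1-yn-1-yl]silane | C[Si](C)(C)C#CCCCB1OC(C)(C)C(C)(C)O1 | intermediate
18 | (S)-1-lithioethyl N,N-diisopropylcarbamate, (−)-sparteine complex | [Li][C@@H](C)OC(=O)N(C(C)C)C(C)C | intermediate
19 | lithium [(1S)-1-(diisopropylcarbamoyloxy)ethyl][5-(trimethylsilyl)pent-4-yn-1-yl](pinacolato)borate | [Li+].CC1(C)O[B-](CCCC#C[Si](C)(C)C)([C@@H](C)OC(=O)N(C(C)C)C(C)C)OC1(C)C | intermediate
20 | trimethyl[(6R)-6-(4,4,5,5-tetramethyl-1,3,2-dioxaborolan-2-yl)hept-1-yn-1-yl]silane | CC1(C)OB(OC1(C)C)[C@H](C)CCCC#C[Si](C)(C)C | intermediate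
21 | trimethyl[(6S)-6-methyl-7-(4,4,5,5-tetramethyl-1,3,2-dioxaborolan-2-yl)hept-1-yn-1-yl]silane | CC1(C)OB(OC1(C)C)C[C@H](C)CCCC#C[Si](C)(C)C | intermediate
22 | (2R)-2-methyl-7-(trimethylsilyl)hept-6-yn-1-ol | OC[C@H](C)CCCC#C[Si](C)(C)C | intermediate
23 | (2R)-2-methylhept-6-yn-1-ol | OC[C@H](C)CCCC#C | intermediate
24 | dimethylaluminium (2R,6E)-7-(dimethylalumanyl)-2,6-dimethylhept-6-en-1-olate | C[Al](C)OC[C@H](C)CCC/C(C)=C/[Al](C)C | intermediate
25 | (2R,6E,8E,10S)-13-(furan-3-yl)-2,6,10-trimethyltrideca-6,8-dien-1-ol | OC[C@H](C)CCC/C(C)=C/C=C/[C@@H](C)CCCc1ccoc1 | intermediate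
26 | 3-[(4S,5E,7E,12R)-13-iodo-4,8,12-trimethyltrideca-5,7-dien-1-yl]furan | IC[C@H](C)CCC/C(C)=C/C=C/[C@@H](C)CCCc1ccoc1 | intermediate
27 | diethyl oxalate | CCOC(=O)C(=O)OCC | starting material
28 | [(2S,6E,8E,10S)-13-(furan-3-yl)-2,6,10-trimethyltrideca-6,8-dien-1-yl]lithium | [Li]C[C@H](C)CCC/C(C)=C/C=C/[C@@H](C)CCCc1ccoc1 | intermediate
29 | ethyl (4R,8E,10E,12S)-15-(furan-3-yl)-4,8,12-trimethyl-2-oxopentadeca-8,10-dienoate | CCOC(=O)C(=O)C[C@H](C)CCC/C(C)=C/C=C/[C@@H](C)CCCc1ccoc1 | intermediate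
30 | propanoic anhydride | CCC(=O)OC(=O)CC | starting material
31 | ethyl (2Z,4R,8E,10E,12S)-15-(furan-3-yl)-4,8,12-trimethyl-2-(propanoyloxy)pentadeca-2,8,10-trienoate | CCOC(=O)/C(OC(=O)CC)=C/[C@H](C)CCC/C(C)=C/C=C/[C@@H](C)CCCc1ccoc1 | intermediate
32 | (5Z)-5-[(2R,6E,8E,10S)-13-(furan-3-yl)-2,6,10-trimethyltrideca-6,8-dien-1-ylidene]-4-hydroxy-3-methylfuran-2(5H)-one | CC1=C(O)/C(=C/[C@H](C)CCC/C(C)=C/C=C/[C@@H](C)CCCc2ccoc2)OC1=O | target

**Totals and risks**

Total step count: 14. Longest linear sequence: 10 steps (steps 2, 3, 4, 5, 6, 10, 11, 12, 13, 14, from 3-bromofuran 4).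

Steps most likely to fail:

Step 14 (Dieckmann closure). The propanoate enolate may lose methylketene instead of cyclising, and any E-enol ester from step 13 would give the E-ylidene. The fallback sets out from dienol 25 and comes back at target 32. Dess–Martin oxidation of 25 (NaHCO3, CH2Cl2, 0 °C) gives (2R,6E,8E,10S)-13-(furan-3-yl)-2,6,10-trimethyltrideca-6,8-dienal F5. Separately, commercial 3-methyltetronic acid is O-methylated (Me2SO4, K2CO3, acetone) to 4-methoxy-3-methylfuran-2(5H)-one F6. Its C-5 lithium enolate (LiN(iPr)2, THF, −78 °C) adds to F5 to give 5-[(2R,6E,8E,10S)-13-(furan-3-yl)-1-hydroxy-2,6,10-trimethyltrideca-6,8-dien-1-yl]-4-methoxy-3-methylfuran-2(5H)-one F7. Mesylation (MsCl, Et3N) and DBU elimination give the thermodynamic Z-ylidene (5Z)-5-[(2R,6E,8E,10S)-13-(furan-3-yl)-2,6,10-trimethyltrideca-6,8-dien-1-ylidene]-4-methoxy-3-methylfuran-2(5H)-one F8. O-Demethylation with n-PrSLi in HMPA at rt then gives 32.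

Step 10 (one-pot carboalumination and cross-coupling). Residual AlMe3 can methylate 14, and the Al-to-Pd transfer may be slow in the presence of the aluminium alkoxide. The fallback sets out from alkyne 12 and alkynol 23 and comes back at dienol 25. The methylalumination of 23 is run as in step 10 but the alkenylalane is quenched with I2 (THF, −30 °C) to give (2R,6E)-7-iodo-2,6-dimethylhept-6-en-1-ol F3. Alkyne 12 is hydroborated with pinacolborane (Cp2Zr(H)Cl 10 mol %, Et3N, 60 °C) to give 2-[(1E,3S)-6-(furan-3-yl)-3-methylhex-1-en-1-yl]-4,4,5,5-tetramethyl-1,3,2-dioxaborolane F4. Suzuki–Miyaura coupling of the two isolated partners (Pd(PPh3)4, 2 M NaOH, THF, 50 °C) gives 25.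

Step 5 (deborylative alkynylation). α-Bromovinyllithium is thermally fragile and the hindered secondary boronic ester may complex slowly. The fallback sets out from boronic ester 10 and comes back at alkyne 12. Matteson homologation with LiCHCl2 (CH2Cl2, LiN(iPr)2, THF, −78 °C → rt) gives 2-[(2S)-1-chloro-5-(furan-3-yl)-2-methylpentyl]-4,4,5,5-tetramethyl-1,3,2-dioxaborolane F1. Buffered oxidation (NaOH, H2O2, 0 °C) gives (2S)-5-(furan-3-yl)-2-methylpentanal F2. Ohira–Bestmann homologation (dimethyl (1-diazo-2-oxopropyl)phosphonate, K2CO3, MeOH, 0 °C) converts F2 into 12.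

**Further compounds**

F1 | step 5 | 2-[(2S)-1-chloro-5-(furan-3-yl)-2-methylpentyl]-4,4,5,5-tetramethyl-1,3,2-dioxaborolane (C-1 epimers) | CC1(C)OB(OC1(C)C)C(Cl)[C@@H](C)CCCc1ccoc1
F2 | step 5 | (2S)-5-(furan-3-yl)-2-methylpentanal | O=C[C@@H](C)CCCc1ccoc1
F3 | step 10 | (2R,6E)-7-iodo-2,6-dimethylhept-6-en-1-ol | OC[C@H](C)CCC/C(C)=C/I
F4 | step 10 | 2-[(1E,3S)-6-(furan-3-yl)-3-methylhex-1-en-1-yl]-4,4,5,5-tetramethyl-1,3,2-dioxaborolane | CC1(C)OB(OC1(C)C)/C=C/[C@@H](C)CCCc1ccoc1
F5 | step 14 | (2R,6E,8E,10S)-13-(furan-3-yl)-2,6,10-trimethyltrideca-6,8-dienal | O=C[C@H](C)CCC/C(C)=C/C=C/[C@@H](C)CCCc1ccoc1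
F6 | step 14 | 4-methoxy-3-methylfuran-2(5H)-one | COC1=C(C)C(=O)OC1
F7 | step 14 | 5-[(2R,6E,8E,10S)-13-(furan-3-yl)-1-hydroxy-2,6,10-trimethyltrideca-6,8-dien-1-yl]-4-methoxy-3-methylfuran-2(5H)-one (diastereomer mixture) | COC1=C(C)C(=O)OC1C(O)[C@H](C)CCC/C(C)=C/C=C/[C@@H](C)CCCc1ccoc1
F8 | step 14 | (5Z)-5-[(2R,6E,8E,10S)-13-(furan-3-yl)-2,6,10-trimethyltrideca-6,8-dien-1-ylidene]-4-methoxy-3-methylfuran-2(5H)-one | CC1=C(OC)/C(=C/[C@H](C)CCC/C(C)=C/C=C/[C@@H](C)CCCc2ccoc2)OC1=O
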